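For more Z, raise G; the question for the hour is how much Z a rise in G buys, and an exponent read from the runs gives a first estimate.

all flasks: J 0.10 M; L 0.50 mM (in portions, 4)

| flask | G | remark | time |
|---|---|---|---|
| ash | 0.0082 M | run made earlier; portions every 40 min |  |
| alder | 0.042 M | run made earlier; portions every 40 min |  |
| elm | 0.14 M | run made earlier; portions every 40 min |  |
| epsilon | 0.00800 M | the portions of L follow each other after 40 min, the first at the start | 15 h |
| delta | 0.0200 M | the portions of L follow each other after 40 min, the first at the start | 15 h |
| eta | 0.0600 M | the portions of L follow each other after 40 min, the first at the start | 15 h |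
| zeta | 0.200 M | the portions of L follow each other after 40 min, the first at the start | 15 h |

- ash (time / h: Z / %): 0.833: 0; 1.50: 0.2; 3.00: 0; 6.00: 0.2; 10.0: 0.2
- alder (time / h: Z / %): 0.833: 0.3; 1.50: 0.2; 3.00: 0.4; 6.00: 0.5; 10.0: 0.9
- elm (time / h: Z / %): 2.00: 0.3; 4.00: 1.3; 6.00: 2.6; 8.00: 3.1; 10.0: 4.1

(scatter of a reading: 0.3 percentage points)

- percent here means J units held: one D counts as two
- on the list of suspects stand: J + L <-> L + Q; G + L + Q -> L + Z; J + Q -> D
- "hardly changes" means that all values lie within two and a half points (for a concentration: within two and a half percent of the largest)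

- [Z] at the end for epsilon, delta, eta, zeta, in this order
- the shape of the row from first to last (rises, then falls / rises all the way / falls all the way / falls, then rises / hardly changes)

Two amounts carry the argument: Z as a share of the J charged, at 10.0 h, in elm (4.1 %) and in alder (0.9 %). Ash, at 0.2 % with a scatter of 0.3 percentage points, is too small to read. Elm's Z stands 4.56 times alder's on 3.33 times the G, so Z reads as rising faster than G. In logarithms that is 0.659 over 0.523, which gives n = 1.26, the apparent order in G.

That reading leans on alder, whose 0.9 % carries the same scatter of 0.3 points. Order one, which the suspect step G + L + Q suggests, puts alder at 1.23 %, a gap of about one scatter. One G per Z, elm's Z has taken hardly any of its G charge, 2.93 %. The reckoning here takes order one and, as an assumption beyond elm's last reading at 10.0 h, runs elm's near-straight curve on to 15 h. The forecast takes order about 1.3 and says “Z rises all the way, and G is never limiting”.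

| Flask | G | Z, reckoned here | Z, forecast |
|---|---|---|---|
| epsilon | 0.00800 M | 0.351 % | 0.200 % |
| delta | 0.0200 M | 0.879 % | 0.600 % |
| eta | 0.0600 M | 2.64 % | 2.40 % |
| zeta | 0.200 M | 8.79 % | 10.5 % |

The flasks end at 0.314 %, 0.779 %, 2.27 % and 6.92 % of the J charged, from 3.14 × 10⁻⁴ M up to 0.00692 M: rises all the way.

    J + L ⇌ L + Q (K = 1.00, k = 440 L mol⁻¹ h⁻¹)
    G + L + Q → L + Z (k = 880 L² mol⁻² h⁻¹)
    J + Q → D (k = 19.0 L mol⁻¹ h⁻¹)

In zeta, D holds 86.1 % of the J charged at 15.0 h. Eta's Z carried up with n gives 10.3 %; the Z in zeta stands at 6.92 %. From eta to zeta the exponent is 0.926. From epsilon to delta it is 0.992.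

The data are calculated with constants of no real substance; scatter was added.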